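**Retrosynthetic overview**
1. Target 23 ⇐ bicyclic triol 18: two site-selective esterifications (4-methoxybenzoate on the equatorial secondary OH, then angelate on the hindered allylic OH; the tertiary OH stays free).
2. 18 ⇐ cyclopentane diene 17: ring-closing metathesis closes the seven-membered ring at the trisubstituted alkene.
3. 17 ⇐ bicyclic β-lactone 10: half-reduction/methallylation sets the anisoate-bearing carbinol; a diol-to-vinyl-carbinol homologation supplies the second alkene.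
4. 10 ⇐ acyclic keto acid 8: aldol-lactonization closes the cyclopentane and a β-lactone together and sets the tertiary carbinol and the ring-fusion CH.
5. 8 ⇐ nerol 1: Sharpless epoxidation sets the angelate-bearing carbon; alkynylalane opening with inversion sets the quaternary methyl carbon. Ring order: cyclopentane + β-lactone first (β-lactone then opened), cycloheptene last.

Assumption: the target is taken exactly as the given SMILES, i.e. the (3R,3aS,4S,8R,8aS)-octahydroazulene; the route is a proposal and has not been run.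

**Route**

Step 1
Reactants: 1 nerol, (2Z)-3,7-dimethylocta-2,6-dien-1-ol
Product: 2 [(2R,3S)-3-methyl-3-(4-methylpent-3-en-1-yl)oxiran-2-yl]methanol, (2R,3S)-2,3-epoxynerol
Conditions: Ti(OiPr)4 (5 mol %), D-(−)-diisopropyl tartrate (7 mol %), tBuOOH, 4 Å MS, CH2Cl2, −20 °C
Reagents that add atoms: tert-butyl hydroperoxide, CC(C)(C)OO
Why: Sharpless asymmetric epoxidation of the (Z)-allylic alcohol with the D-tartrate ligand epoxidises only the allylic alkene from one face, fixing the future angelate-bearing carbon as (2R) and giving the (3S) epoxide carbon that is inverted in step 2.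

Step 2
Reactants: 2 (2R,3S)-2,3-epoxynerol; 3 ethynyl(trimethyl)silane
Product: 5 (2S,3S)-3,7-dimethyl-3-[(trimethylsilyl)ethynyl]oct-6-ene-1,2-diol, via diethyl[(trimethylsilyl)ethynyl]alane 4 (not isolated)
Conditions: 3, n-BuLi, then Et2AlCl, toluene/hexane, 0 °C; then 2, 0 °C to rt
Reagents that add atoms: none
Why: Nozaki–Oshima-type alkynylalane opening of a 2,3-epoxy alcohol takes place at the carbon remote from the hydroxyl (here the tertiary one) with inversion, so the quaternary methyl-bearing carbon is formed with defined configuration next to the untouched secondary carbinol.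

Step 3
Reactants: 5 (2S,3S)-3,7-dimethyl-3-[(trimethylsilyl)ethynyl]oct-6-ene-1,2-diol
Product: 6 (4S)-4-[(3S)-3,7-dimethyl-1-(trimethylsilyl)oct-6-en-1-yn-3-yl]-2,2-dimethyl-1,3-dioxolane
Conditions: Me2C(OMe)2, pyridinium p-toluenesulfonate (cat.), CH2Cl2, rt
Reagents that add atoms: 2,2-dimethoxypropane, COC(C)(C)OC
Why: Acid-catalysed transketalisation masks the 1,2-diol as its acetonide so that no hydroxyl can trap the activated acid in step 6, and no stereocentre is touched.

Step 4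
Reactants: 6 (4S)-4-[(3S)-3,7-dimethyl-1-(trimethylsilyl)oct-6-en-1-yn-3-yl]-2,2-dimethyl-1,3-dioxolane
Product: 7 (3S)-3-[(4S)-2,2-dimethyl-1,3-dioxolan-4-yl]-6-hydroxy-3,7-dimethyloctanoic acid (both C6 epimers)
Conditions: BH3·THF (4 equiv), THF, 0 °C to rt; then NaOH, H2O2, 0 to 40 °C
Reagents that add atoms: hydrogen peroxide, OO
Why: Brown hydroboration–oxidation turns the trisubstituted alkene into the anti-Markovnikov secondary alcohol (configuration irrelevant, oxidised next), while the silylalkyne is hydroborated at the silicon-bearing carbon and alkaline H2O2 takes it through the acylsilane to the carboxylic acid (Zweifel oxidation).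

Step 5
Reactants: 7 (3S)-3-[(4S)-2,2-dimethyl-1,3-dioxolan-4-yl]-6-hydroxy-3,7-dimethyloctanoic acid
Product: 8 (3S)-3-[(4S)-2,2-dimethyl-1,3-dioxolan-4-yl]-3,7-dimethyl-6-oxooctanoic acid
Conditions: Dess–Martin periodinane, CH2Cl2, rt
Reagents that add atoms: none
Why: Dess–Martin oxidation converts the secondary alcohol into the isopropyl ketone without touching the acid or the acetonide and removes the stereo-random carbinol centre.

Step 6
Reactants: 8 (3S)-3-[(4S)-2,2-dimethyl-1,3-dioxolan-4-yl]-3,7-dimethyl-6-oxooctanoic acid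
Product: 10 (1R,2S,5R)-2-[(4S)-2,2-dimethyl-1,3-dioxolan-4-yl]-2-methyl-5-(propan-2-yl)-6-oxabicyclo[3.2.0]heptan-7-one, via carboxylic 4-methylbenzenesulfonic anhydride 9 (not isolated)
Conditions: TsCl, iPr2NEt, LiCl, 4-(pyrrolidin-1-yl)pyridine (1 equiv), CH2Cl2, 23 °C
Reagents that add atoms: none
Why: In this Romo nucleophile-catalysed aldol-lactonization the ammonium enolate adds to the isopropyl ketone and the alkoxide closes the β-lactone, so the cyclopentane and the oxetanone form together; the cis-fused β-lactone forces the new C–O bond syn to the acyl carbon, and the acyl carbon goes anti to the bulky dioxolanyl group (syn to methyl) on the neighbouring quaternary carbon, which sets the tertiary carbinol and the ring-fusion CH.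

Step 7
Reactants: 10 (1R,2S,5R)-2-[(4S)-2,2-dimethyl-1,3-dioxolan-4-yl]-2-methyl-5-(propan-2-yl)-6-oxabicyclo[3.2.0]heptan-7-one; 11 (2-methylprop-2-en-1-yl)magnesium chloride
Product: 13 (1R,2S,3S)-3-[(4S)-2,2-dimethyl-1,3-dioxolan-4-yl]-2-[(1S)-1-hydroxy-3-methylbut-3-en-1-yl]-3-methyl-1-(propan-2-yl)cyclopentan-1-ol, via beta-hydroxy aldehyde 12 (not isolated)
Conditions: iBu2AlH (1.05 equiv), CH2Cl2, −78 °C; then 11, −78 to 0 °C
Reagents that add atoms: none
Why: Proposed new method: one equivalent of iBu2AlH adds to the strained lactone carbonyl and the aluminium hemiacetal opens to aldehyde 12, held as a six-membered O–Al–O chelate with the tertiary alkoxide, so the methallyl Grignard reagent attacks from the convex face anti to the quaternary ring carbon (Cram-chelate and Felkin–Anh models agree) to give the (S)-carbinol, the closest known reaction type being the one-pot iBu2AlH half-reduction/organometallic addition of esters and lactones.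

Step 8
Reactants: 13 (1R,2S,3S)-3-[(4S)-2,2-dimethyl-1,3-dioxolan-4-yl]-2-[(1S)-1-hydroxy-3-methylbut-3-en-1-yl]-3-methyl-1-(propan-2-yl)cyclopentan-1-ol
Product: 14 (1S)-1-{(1S,2S,3R)-3-hydroxy-2-[(1S)-1-hydroxy-3-methylbut-3-en-1-yl]-1-methyl-3-(propan-2-yl)cyclopentyl}ethane-1,2-diol
Conditions: AcOH/H2O (4:1), 40 °C
Reagents that add atoms: none
Why: Mild aqueous acid hydrolysis removes the acetonide without hydrating the 1,1-disubstituted alkene or ionising the tertiary alcohol, and no stereocentre is affected.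

Step 9
Reactants: 14 (1S)-1-{(1S,2S,3R)-3-hydroxy-2-[(1S)-1-hydroxy-3-methylbut-3-en-1-yl]-1-methyl-3-(propan-2-yl)cyclopentyl}ethane-1,2-diol
Product: 15 (2S)-2-hydroxy-2-{(1S,2S,3R)-3-hydroxy-2-[(1S)-1-hydroxy-3-methylbut-3-en-1-yl]-1-methyl-3-(propan-2-yl)cyclopentyl}ethyl 4-methylbenzenesulfonate
Conditions: TsCl (1.05 equiv), Et3N, Bu2SnO (2 mol %), CH2Cl2, 0 °C to rt
Reagents that add atoms: 4-methylbenzenesulfonyl chloride, Cc1ccc(cc1)S(=O)(=O)Cl
Why: Dibutyltin oxide-catalysed sulfonylation through the stannylene acetal of the 1,2-diol selects the primary hydroxyl over the two secondary and the tertiary hydroxyls.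

Step 10
Reactants: 15 (2S)-2-hydroxy-2-{(1S,2S,3R)-3-hydroxy-2-[(1S)-1-hydroxy-3-methylbut-3-en-1-yl]-1-methyl-3-(propan-2-yl)cyclopentyl}ethyl 4-methylbenzenesulfonate
Product: 17 (1R,2S,3S)-2-[(1S)-1-hydroxy-3-methylbut-3-en-1-yl]-3-[(1R)-1-hydroxyprop-2-en-1-yl]-3-methyl-1-(propan-2-yl)cyclopentan-1-ol, via terminal epoxide 16 (not isolated)
Conditions: Me3S+ I− (8 equiv), n-BuLi (7 equiv), THF, −10 °C; then 15, −10 °C to rt
Reagents that add atoms: trimethylsulfonium iodide, C[S+](C)C.[I-]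
Why: The secondary alkoxide closes the terminal epoxide by intramolecular Williamson displacement at the primary carbon (the stereocentre is not attacked), and dimethylsulfonium methylide then opens the epoxide at CH2 and loses Me2S by ylide-mediated elimination, a one-carbon epoxide-to-allylic-alcohol homologation.

Step 11
Reactants: 17 (1R,2S,3S)-2-[(1S)-1-hydroxy-3-methylbut-3-en-1-yl]-3-[(1R)-1-hydroxyprop-2-en-1-yl]-3-methyl-1-(propan-2-yl)cyclopentan-1-ol
Product: 18 (3R,3aS,4S,8R,8aS)-6,8a-dimethyl-3-(propan-2-yl)-1,2,3,3a,4,5,8,8a-octahydroazulene-3,4,8-triol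
Conditions: second-generation Grubbs catalyst (5 mol %), toluene, 80 °C
Reagents that add atoms: none
Why: Ring-closing metathesis between the vinyl and isopropenyl groups, whose arms are trans on the cyclopentane, closes the trans-fused cycloheptene with its trisubstituted alkene and releases ethene, leaving all stereocentres untouched.

Step 12
Reactants: 18 (3R,3aS,4S,8R,8aS)-6,8a-dimethyl-3-(propan-2-yl)-1,2,3,3a,4,5,8,8a-octahydroazulene-3,4,8-triol; 19 4-methoxybenzoyl chloride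
Product: 20 (3R,3aS,4S,8R,8aS)-3,8-dihydroxy-6,8a-dimethyl-3-(propan-2-yl)-1,2,3,3a,4,5,8,8a-octahydroazulen-4-yl 4-methoxybenzoate
Conditions: 19 (1.1 equiv), pyridine, 4-(dimethylamino)pyridine (cat.), CH2Cl2, 0 °C
Reagents that add atoms: none
Why: Acylation with the acid chloride goes to the equatorial secondary hydroxyl because the other secondary hydroxyl is axial and neopentyl (next to the quaternary carbon) and the third is tertiary.

Step 13
Reactants: 20 (3R,3aS,4S,8R,8aS)-3,8-dihydroxy-6,8a-dimethyl-3-(propan-2-yl)-1,2,3,3a,4,5,8,8a-octahydroazulen-4-yl 4-methoxybenzoate; 21 angelic acid, (2Z)-2-methylbut-2-enoic acid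
Product: 23 (3R,3aS,4S,8R,8aS)-3-hydroxy-6,8a-dimethyl-8-{[(2Z)-2-methylbut-2-enoyl]oxy}-3-(propan-2-yl)-1,2,3,3a,4,5,8,8a-octahydroazulen-4-yl 4-methoxybenzoate, via angelic 2,4,6-trichlorobenzoic anhydride 22 (not isolated)
Conditions: 21, 2,4,6-trichlorobenzoyl chloride, Et3N, toluene, rt; then 20, 75 °C
Reagents that add atoms: none
Why: Yamaguchi esterification through the mixed anhydride acylates the hindered allylic hydroxyl without the nucleophilic catalyst that isomerises angelates to tiglates, the tertiary alcohol is inert, and the (Z)-geometry of the acid is carried over.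

**Compound list**
1 | nerol, (2Z)-3,7-dimethylocta-2,6-dien-1-ol | CC(C)=CCC/C(C)=C\CO | starting material
2 | [(2R,3S)-3-methyl-3-(4-methylpent-3-en-1-yl)oxiran-2-yl]methanol | OC[C@H]1O[C@@]1(C)CCC=C(C)C | intermediate
3 | ethynyl(trimethyl)silane | C#C[Si](C)(C)C | starting material
4 | diethyl[(trimethylsilyl)ethynyl]alane | CC[Al](CC)C#C[Si](C)(C)C | intermediate
5 | (2S,3S)-3,7-dimethyl-3-[(trimethylsilyl)ethynyl]oct-6-ene-1,2-diol | OC[C@@H](O)[C@](C)(C#C[Si](C)(C)C)CCC=C(C)C | intermediate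
6 | (4S)-4-[(3S)-3,7-dimethyl-1-(trimethylsilyl)oct-6-en-1-yn-3-yl]-2,2-dimethyl-1,3-dioxolane | CC1(C)OC[C@@H](O1)[C@](C)(C#C[Si](C)(C)C)CCC=C(C)C | intermediate
7 | (3S)-3-[(4S)-2,2-dimethyl-1,3-dioxolan-4-yl]-6-hydroxy-3,7-dimethyloctanoic acid (both C6 epimers) | CC1(C)OC[C@@H](O1)[C@](C)(CC(=O)O)CCC(O)C(C)C | intermediate
8 | (3S)-3-[(4S)-2,2-dimethyl-1,3-dioxolan-4-yl]-3,7-dimethyl-6-oxooctanoic acid | CC1(C)OC[C@@H](O1)[C@](C)(CC(=O)O)CCC(=O)C(C)C | intermediate
9 | (3S)-3-[(4S)-2,2-dimethyl-1,3-dioxolan-4-yl]-3,7-dimethyl-6-oxooctanoic 4-methylbenzenesulfonic anhydride | CC1(C)OC[C@@H](O1)[C@](C)(CC(=O)OS(=O)(=O)c2ccc(C)cc2)CCC(=O)C(C)C | intermediate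
10 | (1R,2S,5R)-2-[(4S)-2,2-dimethyl-1,3-dioxolan-4-yl]-2-methyl-5-(propan-2-yl)-6-oxabicyclo[3.2.0]heptan-7-one | O=C1O[C@@]2(C(C)C)CC[C@](C)([C@H]3COC(C)(C)O3)[C@@H]12 | intermediate
11 | (2-methylprop-2-en-1-yl)magnesium chloride | CC(=C)C[Mg]Cl | starting material
12 | (1R,2R,5S)-5-[(4S)-2,2-dimethyl-1,3-dioxolan-4-yl]-2-hydroxy-5-methyl-2-(propan-2-yl)cyclopentane-1-carbaldehyde | O=C[C@H]1[C@](O)(C(C)C)CC[C@]1(C)[C@H]2COC(C)(C)O2 | intermediate
13 | (1R,2S,3S)-3-[(4S)-2,2-dimethyl-1,3-dioxolan-4-yl]-2-[(1S)-1-hydroxy-3-methylbut-3-en-1-yl]-3-methyl-1-(propan-2-yl)cyclopentan-1-ol | C=C(C)C[C@H](O)[C@H]1[C@](O)(C(C)C)CC[C@]1(C)[C@H]2COC(C)(C)O2 | intermediate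
14 | (1S)-1-{(1S,2S,3R)-3-hydroxy-2-[(1S)-1-hydroxy-3-methylbut-3-en-1-yl]-1-methyl-3-(propan-2-yl)cyclopentyl}ethane-1,2-diol | C=C(C)C[C@H](O)[C@H]1[C@](O)(C(C)C)CC[C@]1(C)[C@H](O)CO | intermediate
15 | (2S)-2-hydroxy-2-{(1S,2S,3R)-3-hydroxy-2-[(1S)-1-hydroxy-3-methylbut-3-en-1-yl]-1-methyl-3-(propan-2-yl)cyclopentyl}ethyl 4-methylbenzenesulfonate | C=C(C)C[C@H](O)[C@H]1[C@](O)(C(C)C)CC[C@]1(C)[C@H](O)COS(=O)(=O)c2ccc(C)cc2 | intermediate
16 | (1R,2S,3S)-2-[(1S)-1-hydroxy-3-methylbut-3-en-1-yl]-3-methyl-3-[(2S)-oxiran-2-yl]-1-(propan-2-yl)cyclopentan-1-ol | C=C(C)C[C@H](O)[C@H]1[C@](O)(C(C)C)CC[C@]1(C)[C@H]2CO2 | intermediate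
17 | (1R,2S,3S)-2-[(1S)-1-hydroxy-3-methylbut-3-en-1-yl]-3-[(1R)-1-hydroxyprop-2-en-1-yl]-3-methyl-1-(propan-2-yl)cyclopentan-1-ol | C=C(C)C[C@H](O)[C@H]1[C@](O)(C(C)C)CC[C@]1(C)[C@H](O)C=C | intermediate
18 | (3R,3aS,4S,8R,8aS)-6,8a-dimethyl-3-(propan-2-yl)-1,2,3,3a,4,5,8,8a-octahydroazulene-3,4,8-triol | O[C@@H]1C=C(C)C[C@H](O)[C@@H]2[C@]1(C)CC[C@@]2(O)C(C)C | intermediate
19 | 4-methoxybenzoyl chloride | COc1ccc(cc1)C(=O)Cl | starting material
20 | (3R,3aS,4S,8R,8aS)-3,8-dihydroxy-6,8a-dimethyl-3-(propan-2-yl)-1,2,3,3a,4,5,8,8a-octahydroazulen-4-yl 4-methoxybenzoate | O[C@@H]1C=C(C)C[C@H](OC(=O)c2ccc(OC)cc2)[C@@H]2[C@]1(C)CC[C@@]2(O)C(C)C | intermediate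
21 | angelic acid, (2Z)-2-methylbut-2-enoic acid | C/C=C(/C)C(=O)O | starting material
22 | (2Z)-2-methylbut-2-enoic 2,4,6-trichlorobenzoic anhydride | C/C=C(/C)C(=O)OC(=O)c1c(Cl)cc(Cl)cc1Cl | intermediate
23 | (3R,3aS,4S,8R,8aS)-3-hydroxy-6,8a-dimethyl-8-{[(2Z)-2-methylbut-2-enoyl]oxy}-3-(propan-2-yl)-1,2,3,3a,4,5,8,8a-octahydroazulen-4-yl 4-methoxybenzoate | C/C=C(/C)C(=O)O[C@@H]1C=C(C)C[C@H](OC(=O)c2ccc(OC)cc2)[C@@H]2[C@]1(C)CC[C@@]2(O)C(C)C | target

**Step count and risk**
Total steps: 13. Longest linear sequence: 13 (from nerol 1).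

The three steps most likely to fail:

Step 6 (aldol-lactonization onto a hindered isopropyl ketone, and its diastereoselectivity). The fallback sets out from 8. The acid is coupled with thiophenol (N,N′-dicyclohexylcarbodiimide, 4-(dimethylamino)pyridine) to give S-phenyl (3S)-3-[(4S)-2,2-dimethyl-1,3-dioxolan-4-yl]-3,7-dimethyl-6-oxooctanethioate F1. Soft enolisation (MgBr2·OEt2, iPr2NEt, CH2Cl2) then closes the cyclopentane by a chelated intramolecular thioester aldol to S-phenyl (1R,2R,5S)-5-[(4S)-2,2-dimethyl-1,3-dioxolan-4-yl]-2-hydroxy-5-methyl-2-(propan-2-yl)cyclopentane-1-carbothioate F2. Fukuyama reduction (Et3SiH, Pd/C, acetone) gives the aldehyde, and the fallback comes back to the route at 12, which is now isolated and allylated with 11 as in the second stage of step 7.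

Step 7 (one-pot half-reduction of the β-lactone and allylation; over-reduction is the main danger). The fallback sets out from 10. Full reduction (LiBH4, THF) gives (1R,2S,3S)-3-[(4S)-2,2-dimethyl-1,3-dioxolan-4-yl]-2-(hydroxymethyl)-3-methyl-1-(propan-2-yl)cyclopentan-1-ol F3. The primary alcohol is oxidised selectively (2,2,6,6-tetramethylpiperidin-1-oxyl, PhI(OAc)2, CH2Cl2) to isolated 12, which is allylated with 11 in the presence of MgBr2·OEt2, and the fallback comes back to the route at 13.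

Step 13 (acylation of the axial, neopentyl allylic hydroxyl without angelate-to-tiglate isomerisation). The fallback sets out from 20. The hydroxyl is acylated with 2-[bis(2,2,2-trifluoroethoxy)phosphoryl]propanoic acid (N,N′-dicyclohexylcarbodiimide, 4-(dimethylamino)pyridine) to give (3R,3aS,4S,8R,8aS)-8-({2-[bis(2,2,2-trifluoroethoxy)phosphoryl]propanoyl}oxy)-3-hydroxy-6,8a-dimethyl-3-(propan-2-yl)-1,2,3,3a,4,5,8,8a-octahydroazulen-4-yl 4-methoxybenzoate F4. A Z-selective Still–Gennari olefination with acetaldehyde (KN(SiMe3)2, 18-crown-6, THF, −78 °C) builds the angelate double bond on the substrate, and the fallback comes back to the route at 23.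

**Further compounds**
F1 | step 6 | S-phenyl (3S)-3-[(4S)-2,2-dimethyl-1,3-dioxolan-4-yl]-3,7-dimethyl-6-oxooctanethioate | CC1(C)OC[C@@H](O1)[C@](C)(CC(=O)Sc2ccccc2)CCC(=O)C(C)C
F2 | step 6 | S-phenyl (1R,2R,5S)-5-[(4S)-2,2-dimethyl-1,3-dioxolan-4-yl]-2-hydroxy-5-methyl-2-(propan-2-yl)cyclopentane-1-carbothioate | O=C(Sc3ccccc3)[C@H]1[C@](O)(C(C)C)CC[C@]1(C)[C@H]2COC(C)(C)O2
F3 | step 7 | (1R,2S,3S)-3-[(4S)-2,2-dimethyl-1,3-dioxolan-4-yl]-2-(hydroxymethyl)-3-methyl-1-(propan-2-yl)cyclopentan-1-ol | OC[C@H]1[C@](O)(C(C)C)CC[C@]1(C)[C@H]2COC(C)(C)O2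
F4 | step 13 | (3R,3aS,4S,8R,8aS)-8-({2-[bis(2,2,2-trifluoroethoxy)phosphoryl]propanoyl}oxy)-3-hydroxy-6,8a-dimethyl-3-(propan-2-yl)-1,2,3,3a,4,5,8,8a-octahydroazulen-4-yl 4-methoxybenzoate | CC(C(=O)O[C@@H]1C=C(C)C[C@H](OC(=O)c2ccc(OC)cc2)[C@@H]2[C@]1(C)CC[C@@]2(O)C(C)C)P(=O)(OCC(F)(F)F)OCC(F)(F)F
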